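## Retrosynthetic overview

Ring numbering (14-membered ring): C1 (methyl-bearing alkene carbon), C2–C4, C5 (carboxyl-bearing alkene carbon), C6, C7 (benzylic), C8/C9 (arene), O10, C11 (CMe2), C12 (carbinol), C13, C14.
Feature used: only the methylenes C13 and C14 lie between the oxygen-bearing C12 and C1 of the Z-trisubstituted C1=C2 alkene, so C12–C13–C14 is a ketone homoenolate and C1 is its alkenyl electrophile.
Target ⇒ (saponification, desilylation, enantioselective reduction at C12) macrocyclic C12 ketone ⇒ (C14–C1, palladium-catalysed opening of a C12 cyclopropanol onto the Z-alkenyl iodide) open-chain iodide/cyclopropanol.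
Open-chain precursor ⇒ (C5=C6, E-selective Wittig) arylacetaldehyde from homogentisic lactone (O10–C11 by phenol alkylation with ethyl 2-bromoisobutyrate, C13/C14 by Kulinkovich cyclopropanation) plus a stabilised phosphorane carrying the Z-iodoalkene (iodo-Wittig on 3-silyloxypropanal).
Ring order: the arene is bought, the lactone ring is opened in step 6, the cyclopropane is built in step 8, and the 14-membered ring is closed in step 11 at the expense of the cyclopropane.

Key step: step 11

Remark: 2, 9, 12 and 15 are taken as catalogue chemicals. C5=C6 is made with a neutral stabilised phosphorane rather than a phosphonate anion, because the arylacetaldehyde enolises easily and the α-alkyl enoate must be E.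

## Route

Step 1
Reactants: 1 ethyltriphenylphosphonium bromide; 2 3-(tert-butyldimethylsilyloxy)propanal
Product: 6 (Z)-tert-butyl[(4-iodopent-3-en-1-yl)oxy]dimethylsilane, via ethylidenetriphenylphosphorane 3 (not isolated), via (1-iodoethyl)triphenylphosphonium iodide 4 (not isolated), via (1-iodoethylidene)triphenylphosphorane 5 (not isolated)
Conditions: n-BuLi, THF, 0 °C; I2, THF, −78 °C; NaN(SiMe3)2, −20 °C; then 2, −78 to −20 °C
Reagents that add atoms: iodine, II
Why: Stork–Zhao-type iodo-Wittig olefination, in which the non-stabilised α-iodo ylide 5 (made by iodination and re-deprotonation of ylide 3) adds to the unbranched aldehyde under kinetic control through the cis-oxaphosphetane, so iodine ends up cis to the chain, which is the Z geometry needed at C1=C2.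

Step 2
Reactants: 6 (Z)-tert-butyl[(4-iodopent-3-en-1-yl)oxy]dimethylsilane
Product: 7 (Z)-4-iodopent-3-en-1-ol
Conditions: camphorsulfonic acid (10 mol %), MeOH, 0 °C to rt
Reagents that add atoms: none
Why: Acid-catalysed methanolysis (solvolytic desilylation) removes a primary TBS ether quickly, and the alkenyl iodide does not react with dilute sulfonic acid in methanol.

Step 3
Reactants: 7 (Z)-4-iodopent-3-en-1-ol
Product: 8 (Z)-2,5-diiodopent-2-ene
Conditions: I2, PPh3, imidazole, CH2Cl2, 0 °C, dark
Reagents that add atoms: iodine, II
Why: Appel-type iodination (Garegg–Samuelsson conditions) displaces the primary oxyphosphonium group by iodide in an SN2 step remote from the alkene, so the Z-alkenyl iodide is carried through unchanged.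

Step 4
Reactants: 8 (Z)-2,5-diiodopent-2-ene (1.1 equiv); 9 methyl (triphenylphosphoranylidene)acetate
Product: 11 methyl (Z)-6-iodo-2-(triphenylphosphoranylidene)hept-5-enoate, via alkylated phosphonium iodide 10 (not isolated)
Conditions: MeCN, reflux; then 1 M aq NaOH, CH2Cl2, 0 °C
Reagents that add atoms: none
Why: C-Alkylation of an ester-stabilised phosphorane with a primary iodide gives salt 10, which is less acidic than the salt of 9 so transylidation does not stall the alkylation, and a cold hydroxide wash deprotonates it to the α-alkylated ylide while the sp2 C–I bond is inert to SN2 attack.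

Step 5
Reactants: 12 homogentisic acid γ-lactone (5-hydroxy-1-benzofuran-2(3H)-one)
Product: 13 5-(triisopropylsilyloxy)-1-benzofuran-2(3H)-one
Conditions: iPr3SiCl, imidazole, DMF, rt
Reagents that add atoms: chlorotriisopropylsilane, CC(C)[Si](Cl)(C(C)C)C(C)C
Why: Imidazole-promoted silylation of the only free hydroxyl group, with the bulky triisopropylsilyl aryl ether chosen because it must later survive hydride, carbonate, Grignard and palladium/carbonate conditions.

Step 6
Reactants: 13 5-(triisopropylsilyloxy)-1-benzofuran-2(3H)-one
Product: 14 2-(2-hydroxyethyl)-4-(triisopropylsilyloxy)phenol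
Conditions: LiBH4, THF, 0 °C to rt; aq NH4Cl
Reagents that add atoms: none
Why: Hydride reduction of the activated aryl ester (lactone) opens the five-membered ring to the C9 phenol and the C6 primary alcohol without attacking the hindered aryl silyl ether.

Step 7
Reactants: 14 2-(2-hydroxyethyl)-4-(triisopropylsilyloxy)phenol; 15 ethyl 2-bromo-2-methylpropanoate (3 equiv)
Product: 16 ethyl 2-[2-(2-hydroxyethyl)-4-(triisopropylsilyloxy)phenoxy]-2-methylpropanoate
Conditions: Cs2CO3 (2 equiv), dry MeCN, 70 °C
Reagents that add atoms: none
Why: Williamson-type O-alkylation of a phenoxide with the activated tertiary α-bromo ester (the fibrate ether synthesis) forms the hindered O10–C11 bond, carbonate deprotonates only the phenol so the primary alcohol stays free, and excess bromide compensates for its loss by elimination.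

Step 8
Reactants: 16 ethyl 2-[2-(2-hydroxyethyl)-4-(triisopropylsilyloxy)phenoxy]-2-methylpropanoate
Product: 17 1-{2-[2-(2-hydroxyethyl)-4-(triisopropylsilyloxy)phenoxy]propan-2-yl}cyclopropan-1-ol
Conditions: EtMgBr (4.5 equiv, syringe pump), Ti(OiPr)4 (0.5 equiv), THF, 0 °C to rt; aq NH4Cl
Reagents that add atoms: ethylmagnesium bromide, CC[Mg]Br
Why: Kulinkovich cyclopropanation, in which the titanacyclopropane formed from EtMgBr and Ti(OiPr)4 acts as a 1,2-dicarbanion on the ester carbonyl and delivers C13 and C14, while the first equivalent of Grignard reagent only deprotonates the primary alcohol and the aryl silyl ether is inert.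

Step 9
Reactants: 17 1-{2-[2-(2-hydroxyethyl)-4-(triisopropylsilyloxy)phenoxy]propan-2-yl}cyclopropan-1-ol
Product: 19 {2-[2-(1-hydroxycyclopropyl)propan-2-yloxy]-5-(triisopropylsilyloxy)phenyl}acetaldehyde, via alkoxysulfonium chloride 18 (not isolated)
Conditions: (COCl)2 (1.2 equiv), DMSO (2.4 equiv), CH2Cl2, −78 °C; 17; Et3N (5 equiv), −78 to −20 °C; used crude
Reagents that add atoms: none
Why: Swern oxidation, in which near-stoichiometric chlorodimethylsulfonium chloride is captured by the unhindered primary alcohol to give 18 that collapses with Et3N to the aldehyde, whereas the tertiary cyclopropanol has no carbinol hydrogen, is shielded by the quaternary C11 and meets no metal or one-electron oxidant that would open it.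

Step 10
Reactants: 19 {2-[2-(1-hydroxycyclopropyl)propan-2-yloxy]-5-(triisopropylsilyloxy)phenyl}acetaldehyde; 11 methyl (Z)-6-iodo-2-(triphenylphosphoranylidene)hept-5-enoate (1.3 equiv)
Product: 20 methyl (2E,5Z)-2-(2-{2-[2-(1-hydroxycyclopropyl)propan-2-yloxy]-5-(triisopropylsilyloxy)phenyl}ethylidene)-6-iodohept-5-enoate
Conditions: CH2Cl2, rt to 40 °C
Reagents that add atoms: none
Why: Wittig olefination with an α-alkylated ester-stabilised phosphorane places the ester trans to the C7 methylene (E at C5=C6), and its neutral salt-free medium avoids enolisation of the arylacetaldehyde, migration of the new alkene towards the arene and base-induced opening of the free cyclopropanol.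

Step 11
Reactants: 20 methyl (2E,5Z)-2-(2-{2-[2-(1-hydroxycyclopropyl)propan-2-yloxy]-5-(triisopropylsilyloxy)phenyl}ethylidene)-6-iodohept-5-enoate
Product: 21 14-membered C12 ketone (1Z,5E; triisopropylsilyl ether, methyl ester)
Conditions: Pd2(dba)3 (10 mol %), XPhos (40 mol %), Cs2CO3 (3 equiv), degassed toluene, 80 °C, 20 added by syringe pump over 12 h (final 1 mM)
Reagents that add atoms: none
Why: Zerovalent palladium inserts into the C1–I bond of 20 with retention, carbonate-assisted exchange of iodide for the tertiary cyclopropanolate gives a palladium alkoxide, strain-driven β-carbon elimination opens the three-membered ring to a primary C14–palladium homoenolate with the carbonyl at C12, and reductive elimination joins C14 to C1. The closest known reaction type is the palladium-catalysed ring-opening cross-coupling of tertiary cyclopropanols (ketone homoenolates) with aryl and alkenyl halides, which is also known intramolecularly for common ring sizes. The 14-membered ring closes end to end by reductive elimination from a 15-membered palladacycle under pseudo-high dilution, and the ortho-disubstituted arene, the C11 gem-dimethyl group and the two trisubstituted alkenes act as turn elements that shorten the distance between the chain ends. No stereocentre is created; the Z geometry of C1=C2 is controlled by the geometry of the iodide, because oxidative addition and reductive elimination at an alkenyl carbon are both stereoretentive. Regioselectivity of ring opening is secured by the substrate, since the two cyclopropane methylenes are equivalent and C11 is quaternary, so only one homoenolate can form and the ketone cannot enolise towards C11. Chemoselectivity requires reductive elimination to outrun β-hydride elimination at C13 and alkoxide capture to outrun Heck-type insertion into C5=C6: the bulky electron-rich biarylphosphine speeds C–C reductive elimination, while C5=C6 is trisubstituted, electron-poor and fully substituted at C5, the carbon a 5-exo insertion would have to attack, and toluene keeps iodide on palladium.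

Step 12
Reactants: 21 14-membered C12 ketone (1Z,5E; triisopropylsilyl ether, methyl ester)
Product: 22 (12R)-carbinol (1Z,5E; triisopropylsilyl ether, methyl ester)
Conditions: (S)-2-methyl-CBS-oxazaborolidine (0.5 equiv), catecholborane (2 equiv), toluene, −78 to −40 °C; MeOH, then aq NaHCO3
Reagents that add atoms: none
Why: Corey–Bakshi–Shibata reduction, in which the ketone binds the (S)-oxazaborolidine–borane complex through the lone pair on the side of the small C13 methylene and away from the quaternary C11, so hydride reaches the Si face of C12 and gives the R carbinol (the sense known for tert-alkyl and aryl methyl ketones), while catecholborane at low temperature leaves the enoate and C1=C2 untouched.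

Step 13
Reactants: 22 (12R)-carbinol (1Z,5E; triisopropylsilyl ether, methyl ester)
Product: 23 methyl ester of the target
Conditions: Bu4NF (1.1 equiv), AcOH (1.1 equiv), THF, 0 °C
Reagents that add atoms: none
Why: Fluoride-induced desilylation is driven by Si–F bond formation, and acetic acid buffers the phenoxide so that the ester, the skipped arene/enoate system and the non-epimerisable C12 centre stay untouched.

Step 14
Reactants: 23 methyl ester of the target
Product: 24 target
Conditions: LiOH (10 equiv), degassed THF/MeOH/H2O, rt to 40 °C; then 1 M HCl to pH 3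
Reagents that add atoms: lithium hydroxide, [Li+].[OH-]
Why: Saponification (acyl–oxygen cleavage) of the methyl enoate followed by mild acidification gives the acid, carboxylate formation suppresses γ-deprotonation at C7, and nothing after step 12 touches C12, so the R configuration is retained.

## Compound list

1 | ethyltriphenylphosphonium bromide | CC[P+](c1ccccc1)(c1ccccc1)c1ccccc1.[Br-] | starting material
2 | 3-(tert-butyldimethylsilyloxy)propanal | O=CCCO[Si](C)(C)C(C)(C)C | starting material
3 | ethylidenetriphenylphosphorane | CC=P(c1ccccc1)(c1ccccc1)c1ccccc1 | intermediate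
4 | (1-iodoethyl)triphenylphosphonium iodide | CC(I)[P+](c1ccccc1)(c1ccccc1)c1ccccc1.[I-] | intermediate
5 | (1-iodoethylidene)triphenylphosphorane | CC(I)=P(c1ccccc1)(c1ccccc1)c1ccccc1 | intermediate
6 | (Z)-tert-butyl[(4-iodopent-3-en-1-yl)oxy]dimethylsilane | C/C(I)=C/CCO[Si](C)(C)C(C)(C)C | intermediate
7 | (Z)-4-iodopent-3-en-1-ol | C/C(I)=C/CCO | intermediate
8 | (Z)-2,5-diiodopent-2-ene | C/C(I)=C/CCI | intermediate
9 | methyl (triphenylphosphoranylidene)acetate | COC(=O)C=P(c1ccccc1)(c1ccccc1)c1ccccc1 | starting material
10 | [(Z)-6-iodo-1-methoxy-1-oxohept-5-en-2-yl]triphenylphosphonium iodide | C/C(I)=C/CCC(C(=O)OC)[P+](c1ccccc1)(c1ccccc1)c1ccccc1.[I-] | intermediate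
11 | methyl (Z)-6-iodo-2-(triphenylphosphoranylidene)hept-5-enoate | C/C(I)=C/CCC(C(=O)OC)=P(c1ccccc1)(c1ccccc1)c1ccccc1 | intermediate
12 | homogentisic acid γ-lactone | O=C1Cc2cc(O)ccc2O1 | starting material
13 | 5-(triisopropylsilyloxy)-1-benzofuran-2(3H)-one | O=C1Cc2cc(O[Si](C(C)C)(C(C)C)C(C)C)ccc2O1 | intermediate
14 | 2-(2-hydroxyethyl)-4-(triisopropylsilyloxy)phenol | OCCc1cc(O[Si](C(C)C)(C(C)C)C(C)C)ccc1O | intermediate
15 | ethyl 2-bromo-2-methylpropanoate | CCOC(=O)C(C)(C)Br | starting material
16 | ethyl 2-[2-(2-hydroxyethyl)-4-(triisopropylsilyloxy)phenoxy]-2-methylpropanoate | CCOC(=O)C(C)(C)Oc1ccc(O[Si](C(C)C)(C(C)C)C(C)C)cc1CCO | intermediate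
17 | 1-{2-[2-(2-hydroxyethyl)-4-(triisopropylsilyloxy)phenoxy]propan-2-yl}cyclopropan-1-ol | OCCc1cc(O[Si](C(C)C)(C(C)C)C(C)C)ccc1OC(C)(C)C1(O)CC1 | intermediate
18 | dimethyl(2-arylethoxy)sulfonium chloride derived from 17 | C[S+](C)OCCc1cc(O[Si](C(C)C)(C(C)C)C(C)C)ccc1OC(C)(C)C1(O)CC1.[Cl-] | intermediate
19 | {2-[2-(1-hydroxycyclopropyl)propan-2-yloxy]-5-(triisopropylsilyloxy)phenyl}acetaldehyde | O=CCc1cc(O[Si](C(C)C)(C(C)C)C(C)C)ccc1OC(C)(C)C1(O)CC1 | intermediate
20 | methyl (2E,5Z)-2-(2-{2-[2-(1-hydroxycyclopropyl)propan-2-yloxy]-5-(triisopropylsilyloxy)phenyl}ethylidene)-6-iodohept-5-enoate | C/C(I)=C/CC/C(C(=O)OC)=C\Cc1cc(O[Si](C(C)C)(C(C)C)C(C)C)ccc1OC(C)(C)C1(O)CC1 | intermediate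
21 | 14-membered C12 ketone (1Z,5E; triisopropylsilyl ether, methyl ester) | C/C1=C/CC/C(C(=O)OC)=C\Cc2cc(O[Si](C(C)C)(C(C)C)C(C)C)ccc2OC(C)(C)C(=O)CC1 | intermediate
22 | (12R)-carbinol (1Z,5E; triisopropylsilyl ether, methyl ester) | C/C1=C/CC/C(C(=O)OC)=C\Cc2cc(O[Si](C(C)C)(C(C)C)C(C)C)ccc2OC(C)(C)[C@H](O)CC1 | intermediate
23 | methyl ester of the target | C/C1=C/CC/C(C(=O)OC)=C\Cc2cc(O)ccc2OC(C)(C)[C@H](O)CC1 | intermediate
24 | target | C/C1=C/CC/C(C(=O)O)=C\Cc2cc(O)ccc2OC(C)(C)[C@H](O)CC1 | target

## Step count and risks

Total step count: 14.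
Longest linear sequence: 10 (steps 5–14, from 12). The phosphorane branch (steps 1–4) joins at step 10.

**Risk 1: step 11.**
- Ring closure may be outrun by several processes:
  - β-hydride elimination of the C14 palladium homoenolate followed by hydrodeiodination
  - insertion of the alkenylpalladium into the nearby C5=C6 enoate
  - carbonate-induced migration of C5=C6 towards the arene
  - intermolecular coupling
- Fallback (sets out from 20, comes back at 22): the same C14–C1 bond is closed by a B-alkyl Suzuki–Miyaura macrocyclisation. N-Bromosuccinimide (CH2Cl2, 0 °C) opens the cyclopropanol of 20 electrophilically to the β-bromo ketone F1, and Et3N eliminates HBr from it to the vinyl ketone F2. CBS reduction with the (S)-catalyst and catecholborane sets C12 on the open chain and should give the (R)-allylic alcohol F3. 9-BBN-H (2.2 equiv, THF) adds only to the terminal alkene and masks the hydroxyl group as its borinate, giving the C14 trialkylborane F4. This is added slowly to PdCl2(dppf), AsPh3 and Cs2CO3 in DMF/THF/H2O at room temperature. Transmetalation from boron needs no β-carbon elimination, the resulting alkylpalladium has no carbonyl-activated β-hydrogens, and aqueous work-up frees the carbinol to give 22.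

**Risk 2: step 12.**
- The neopentyl-type ketone may be reduced slowly. Facial discrimination may be poor if the macrocycle conformation overrides the large/small reading of the catalyst. C1=C2 may be hydroborated during a prolonged reaction.
- Fallback (sets out from 21, comes back at 22): resolution replaces asymmetric induction. NaBH4 (MeOH, 0 °C) reduces 21 without stereocontrol to the racemic carbinol F5. Esterification with (S)-O-methylmandelic acid (EDC, DMAP, CH2Cl2) gives the (12R)-mandelate ester F6 and the (12S)-mandelate ester F7, which are separated by chromatography. K2CO3 in MeOH, in which exchange at the methyl ester is degenerate, cleaves F6 to 22.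

**Risk 3: step 9.**
- The activated sulfoxide may attack the free cyclopropanol with oxidative ring opening. The arylacetaldehyde may enolise or self-condense during the amine stage.
- Fallback (sets out from 17, comes back at 20): the cyclopropanol is masked during the oxidation and the olefination. Both hydroxyl groups of 17 are silylated (Et3SiOTf, 2,6-lutidine, CH2Cl2) to the bis(triethylsilyl) ether F8. Swern conditions with excess reagent oxidise the primary triethylsilyl ether directly, a known selective oxidative desilylation, to the silyl-protected aldehyde F9. Wittig reaction with 11 gives the silyl-protected iodide F10. PPTS in MeOH then removes the triethylsilyl group in the presence of the aryl triisopropylsilyl ether to give 20.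

## Further compounds

F1 | step 11 | β-bromo ketone (open chain, C14 bromide, C12 ketone) | C/C(I)=C/CC/C(C(=O)OC)=C\Cc1cc(O[Si](C(C)C)(C(C)C)C(C)C)ccc1OC(C)(C)C(=O)CCBr
F2 | step 11 | vinyl ketone (open chain, C13=C14) | C/C(I)=C/CC/C(C(=O)OC)=C\Cc1cc(O[Si](C(C)C)(C(C)C)C(C)C)ccc1OC(C)(C)C(=O)C=C
F3 | step 11 | (R)-allylic alcohol (open chain) | C/C(I)=C/CC/C(C(=O)OC)=C\Cc1cc(O[Si](C(C)C)(C(C)C)C(C)C)ccc1OC(C)(C)[C@H](O)C=C
F4 | step 11 | C14 trialkylborane with C12 O-borinate (9-BBN adduct of F3) | C/C(I)=C/CC/C(C(=O)OC)=C\Cc1cc(O[Si](C(C)C)(C(C)C)C(C)C)ccc1OC(C)(C)[C@H](OB1C2CCCC1CCC2)CCB1C2CCCC1CCC2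
F5 | step 12 | racemic carbinol (racemate of 22) | C/C1=C/CC/C(C(=O)OC)=C\Cc2cc(O[Si](C(C)C)(C(C)C)C(C)C)ccc2OC(C)(C)C(O)CC1
F6 | step 12 | (12R)-mandelate ester ((S)-O-methylmandelate of 22) | C/C1=C/CC/C(C(=O)OC)=C\Cc2cc(O[Si](C(C)C)(C(C)C)C(C)C)ccc2OC(C)(C)[C@H](OC(=O)[C@@H](OC)c2ccccc2)CC1
F7 | step 12 | (12S)-mandelate ester ((S)-O-methylmandelate of the enantiomer of 22) | C/C1=C/CC/C(C(=O)OC)=C\Cc2cc(O[Si](C(C)C)(C(C)C)C(C)C)ccc2OC(C)(C)[C@@H](OC(=O)[C@@H](OC)c2ccccc2)CC1
F8 | step 9 | bis(triethylsilyl) ether of 17 | CC[Si](CC)(CC)OCCc1cc(O[Si](C(C)C)(C(C)C)C(C)C)ccc1OC(C)(C)C1(O[Si](CC)(CC)CC)CC1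
F9 | step 9 | silyl-protected aldehyde (triethylsilyl ether of 19) | O=CCc1cc(O[Si](C(C)C)(C(C)C)C(C)C)ccc1OC(C)(C)C1(O[Si](CC)(CC)CC)CC1
F10 | step 9 | silyl-protected iodide (triethylsilyl ether of 20) | C/C(I)=C/CC/C(C(=O)OC)=C\Cc1cc(O[Si](C(C)C)(C(C)C)C(C)C)ccc1OC(C)(C)C1(O[Si](CC)(CC)CC)CC1
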